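## Retrosynthetic overview

1. Enabling feature: C1 of ring B (the CH carrying the 4-hydroxyphenyl ring C) is a para-hydroxybenzylic carbon, i.e. a latent para-quinone methide. Its neighbour C7a of resorcinol ring A lies ortho to the C7 oxygen and para to the C5 oxygen. The C1–C7a bond is therefore a Friedel–Crafts bond, the one nature closes in 8–8'-linked resveratrol dimers. The side-chain carbinol carbon is a second para-hydroxybenzylic carbon, so the target is two identical aryl–C–C–aryl halves joined at C2–C3, with a hidden meso relationship between C2 and C3.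
2. Disconnections: C1–C7a (closes ring B) gives an open-chain γ-hydroxy ketone. Both para-oxybenzylic carbons go back to C=O, giving a meso 1,4-diketone with two enantiotopic carbonyl groups. C2–C3 goes back to alkylation of a deoxybenzoin enolate with the α-bromide of the same deoxybenzoin, and the deoxybenzoin comes from ketone α-arylation.
3. Ring order: rings A, C, D and E are bought as phenols; ring B is the only ring made and is closed in the key step.
4. Stereochemistry: a chiral hydrogenation catalyst picks one carbonyl of the meso diketone. The carbinol centre it creates fixes the absolute sense of C2 and C3 and is then sacrificed on ionisation. C1 follows from the ring closure, and the last carbinol centre comes from an oxazaborolidine-controlled reduction before global desilylation.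

Key step: step 6

Remarks
- Locants: indane numbering with C1 = carbon bearing the 4-oxyphenyl ring, C2 = carbon bearing the 3,5-dioxyphenyl ring, C3 = carbon bearing the side chain, ring A oxygens on C5 and C7. TBSO = tert-butyldimethylsilyloxy.
- Assumption: in step 6 the carbonyl next to the (S)-configured α-carbon is the matched one for the (R)-XylBINAP/(R,R)-DPEN catalyst (like-configured, Felkin–Anh-type pairing, as in dynamic kinetic resolutions of α-aryl ketones). If the pairing is the opposite one, the enantiomeric catalyst is used and nothing else changes, because the carbinol centre it makes is erased in the same step.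
- Silyl ethers are used on all six phenols because the final para-hydroxybenzylic alcohol tolerates neither strong Lewis acids nor hydrogenolysis.

## Route

Step 1
Reactants: 1 4'-hydroxyacetophenone
Product: 2 4'-(TBSO)acetophenone
Conditions: TBSCl, imidazole, DMF, 20 °C
Reagents that add atoms: tert-butyldimethylsilyl chloride (TBSCl), CC(C)(C)[Si](C)(C)Cl
Why: Silylation of a phenol with a silyl chloride and imidazole (silyl ether formation) is fast and selective, and the aryl silyl ether survives the weak base and acid used later and leaves under buffered fluoride at the end; no stereocentre is formed.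

Step 2
Reactants: 3 5-bromoresorcinol
Product: 4 1-bromo-3,5-bis(TBSO)benzene
Conditions: TBSCl (2.2 equiv), imidazole, DMF, 20 °C
Reagents that add atoms: tert-butyldimethylsilyl chloride (TBSCl), CC(C)(C)[Si](C)(C)Cl
Why: The same silyl ether formation protects both phenols of the resorcinol unit, whose silyloxy groups still activate the ring carbon ortho and para to them for the later ring closure; no stereocentre is formed.

Step 3
Reactants: 2 4'-(TBSO)acetophenone, 4 1-bromo-3,5-bis(TBSO)benzene
Product: 5 2-[3,5-bis(TBSO)phenyl]-1-[4-(TBSO)phenyl]ethan-1-one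
Conditions: Pd(OAc)2 (2 mol%), 2-dicyclohexylphosphino-2'-methylbiphenyl (4 mol%), K3PO4, toluene, 80 °C
Reagents that add atoms: none
Why: Palladium-catalysed α-arylation of a ketone enolate with an aryl bromide (bulky biarylphosphine, K3PO4 as a base mild enough for aryl silyl ethers) joins the two rings of the deoxybenzoin at the methyl carbon, a slight excess of 2 suppressing diarylation; no stereocentre is formed.

Step 4
Reactants: 5 2-[3,5-bis(TBSO)phenyl]-1-[4-(TBSO)phenyl]ethan-1-one
Product: 6 racemic 2-bromo-2-[3,5-bis(TBSO)phenyl]-1-[4-(TBSO)phenyl]ethan-1-one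
Conditions: LiN(SiMe3)2 (1.05 equiv), THF, −78 °C; enolate solution added to NBS (1.1 equiv), THF, −78 °C; AcOH quench (1.05 equiv)
Reagents that add atoms: N-bromosuccinimide (NBS), O=C1CCC(=O)N1Br
Why: α-Bromination of a preformed lithium enolate with N-bromosuccinimide places bromine on the doubly activated α-carbon far faster than NBS attacks the silyloxy-arene rings, and inverse addition keeps the bromo ketone away from unreacted enolate; the new stereocentre is formed racemic, which is immaterial because it is equilibrated in the next step.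

Step 5
Reactants: 5 2-[3,5-bis(TBSO)phenyl]-1-[4-(TBSO)phenyl]ethan-1-one, 6 racemic 2-bromo-2-[3,5-bis(TBSO)phenyl]-1-[4-(TBSO)phenyl]ethan-1-one
Product: 8 meso-(2R,3S)-2,3-bis[3,5-bis(TBSO)phenyl]-1,4-bis[4-(TBSO)phenyl]butane-1,4-dione, via diketone diastereomer mixture 7 (not isolated)
Conditions: 5, LiN(SiMe3)2 (1.0 equiv), THF, −78 °C; then 6 (1.0 equiv), −78 → 0 °C; aqueous work-up; DBU (0.2 equiv), dry MeCN/toluene, 40 → 0 °C, crystallisation
Reagents that add atoms: none
Why: Alkylation of the lithium enolate of 5 with its own α-bromo ketone 6 (the classical route to 2,3-diaryl-1,4-diketones of the bidesyl type) forms the central C2–C3 bond between the two α-carbons, the 8–8' bond of the biosynthesis; because both partners share one skeleton any bromine–lithium exchange between them is degenerate, and because both new stereocentres are epimerisable α-aryl ketone carbons the mixture 7 should be funnelled by catalytic DBU and crystallisation (crystallisation-induced diastereomer transformation) into the less soluble meso isomer.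

Step 6
Reactants: 8 meso-(2R,3S)-2,3-bis[3,5-bis(TBSO)phenyl]-1,4-bis[4-(TBSO)phenyl]butane-1,4-dione
Product: 11 [(1R,2S,3R)-2-[3,5-bis(TBSO)phenyl]-5,7-bis(TBSO)-1-[4-(TBSO)phenyl]-2,3-dihydro-1H-inden-3-yl][4-(TBSO)phenyl]methanone, via hydroxy ketone 9 (not isolated), via quinone methide cation 10 (not isolated)
Conditions: trans-RuH(η1-BH4)[(R)-XylBINAP][(R,R)-DPEN] (1 mol%), H2 (8 atm), iPrOH/THF, 25 °C, stopped after 1 equiv H2; evaporation; BF3·OEt2 (0.5 equiv), CH2Cl2, −40 °C; then DBU (1 equiv), 20 °C
Reagents that add atoms: none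
Why: The Noyori-type ruthenium hydride should hydrogenate, of the two enantiotopic aryl ketones of 8, the one whose α-carbon has the matching configuration and leave the mismatched one, which is also masked as the cyclic hemiketal of 9; BF3·OEt2 then ionises the para-silyloxybenzylic carbinol to the O-silylated para-quinone methide cation 10, which the neighbouring resorcinol ring attacks at the carbon ortho to one and para to the other silyloxy group. The closest known reaction types are the asymmetric hydrogenation of α-stereogenic aryl ketones and the Lewis-acid Friedel–Crafts cyclisation of para-quinone methides to indane-type resveratrol dimers, which copies the biosynthetic ring closure. Ring B closes in the 5-exo-trig mode with respect to the exocyclic C=C of the quinone methide (a Friedel–Crafts alkylation in which the arene bond ends up inside the ring). C2 and C3 are carried over unchanged from the meso diketone and their absolute sense is fixed by the catalyst's choice of carbonyl group; C1 is set by attack on the face of the planar cation that puts ring C trans to the C2 aryl group; the carbinol centre made by the catalyst is erased once it has broken the symmetry, and DBU returns any 2,3-cis ketone to the all-trans isomer by enolisation at C3. The step needs reduction of one carbonyl only and ionisation at one benzylic carbon only, which the catalyst mismatch, the hemiketal and the inability of a ketone to ionise secure, and it needs ring closure to outrun loss of the C2 proton from 10, which the low temperature and the five-membered transition state with an electron-rich arene favour.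

Step 7
Reactants: 11 [(1R,2S,3R)-2-[3,5-bis(TBSO)phenyl]-5,7-bis(TBSO)-1-[4-(TBSO)phenyl]-2,3-dihydro-1H-inden-3-yl][4-(TBSO)phenyl]methanone
Product: 12 (S)-[(1R,2S,3R)-2-[3,5-bis(TBSO)phenyl]-5,7-bis(TBSO)-1-[4-(TBSO)phenyl]-2,3-dihydro-1H-inden-3-yl][4-(TBSO)phenyl]methanol
Conditions: 2-methyl-CBS-oxazaborolidine (0.3 equiv, the enantiomer that gives the (S)-carbinol), BH3·SMe2, THF, −20 → 20 °C; MeOH quench
Reagents that add atoms: none
Why: Corey–Bakshi–Shibata reduction with the appropriate catalyst enantiomer delivers hydride under reagent control to the carbonyl face that gives the (S)-carbinol when the 4-silyloxyphenyl ring is the large and the indanyl carbon the small substituent, a control expected to override the inherent bias of the neighbouring C3 centre, which itself stays trans because that is also its thermodynamic position.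

Step 8
Reactants: 12 (S)-[(1R,2S,3R)-2-[3,5-bis(TBSO)phenyl]-5,7-bis(TBSO)-1-[4-(TBSO)phenyl]-2,3-dihydro-1H-inden-3-yl][4-(TBSO)phenyl]methanol
Product: 13 (1R,2S,3R)-2-(3,5-dihydroxyphenyl)-3-[(S)-hydroxy(4-hydroxyphenyl)methyl]-1-(4-hydroxyphenyl)-2,3-dihydro-1H-indene-5,7-diol (CNP0214825.2)
Conditions: Bu4NF (7 equiv), AcOH (7 equiv), THF, 0 °C
Reagents that add atoms: none
Why: Fluoride-induced cleavage of the six aryl silyl ethers (desilylation) under acetic acid buffering frees the phenols without base- or acid-triggered quinone methide formation at the para-hydroxybenzylic carbinol, so no stereocentre is touched.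

## Compound list

1 | 4'-hydroxyacetophenone | CC(=O)c1ccc(O)cc1 | starting material
2 | 4'-(TBSO)acetophenone | CC(=O)c1ccc(O[Si](C)(C)C(C)(C)C)cc1 | intermediate
3 | 5-bromoresorcinol | Oc1cc(O)cc(Br)c1 | starting material
4 | 1-bromo-3,5-bis(TBSO)benzene | Brc1cc(O[Si](C)(C)C(C)(C)C)cc(O[Si](C)(C)C(C)(C)C)c1 | intermediate
5 | 2-[3,5-bis(TBSO)phenyl]-1-[4-(TBSO)phenyl]ethan-1-one | O=C(Cc1cc(O[Si](C)(C)C(C)(C)C)cc(O[Si](C)(C)C(C)(C)C)c1)c1ccc(O[Si](C)(C)C(C)(C)C)cc1 | intermediate
6 | racemic 2-bromo-2-[3,5-bis(TBSO)phenyl]-1-[4-(TBSO)phenyl]ethan-1-one | O=C(C(Br)c1cc(O[Si](C)(C)C(C)(C)C)cc(O[Si](C)(C)C(C)(C)C)c1)c1ccc(O[Si](C)(C)C(C)(C)C)cc1 | intermediate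
7 | 2,3-bis[3,5-bis(TBSO)phenyl]-1,4-bis[4-(TBSO)phenyl]butane-1,4-dione, dl/meso mixture (not isolated) | O=C(C(c1cc(O[Si](C)(C)C(C)(C)C)cc(O[Si](C)(C)C(C)(C)C)c1)C(c1cc(O[Si](C)(C)C(C)(C)C)cc(O[Si](C)(C)C(C)(C)C)c1)C(=O)c1ccc(O[Si](C)(C)C(C)(C)C)cc1)c1ccc(O[Si](C)(C)C(C)(C)C)cc1 | intermediate
8 | meso-(2R,3S)-2,3-bis[3,5-bis(TBSO)phenyl]-1,4-bis[4-(TBSO)phenyl]butane-1,4-dione | O=C([C@@H](c1cc(O[Si](C)(C)C(C)(C)C)cc(O[Si](C)(C)C(C)(C)C)c1)[C@@H](c1cc(O[Si](C)(C)C(C)(C)C)cc(O[Si](C)(C)C(C)(C)C)c1)C(=O)c1ccc(O[Si](C)(C)C(C)(C)C)cc1)c1ccc(O[Si](C)(C)C(C)(C)C)cc1 | intermediate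
9 | (2R,3S,4S)-2,3-bis[3,5-bis(TBSO)phenyl]-4-hydroxy-1,4-bis[4-(TBSO)phenyl]butan-1-one, open form of its cyclic hemiketal (not isolated) | O=C([C@@H](c1cc(O[Si](C)(C)C(C)(C)C)cc(O[Si](C)(C)C(C)(C)C)c1)[C@@H](c1cc(O[Si](C)(C)C(C)(C)C)cc(O[Si](C)(C)C(C)(C)C)c1)[C@H](O)c1ccc(O[Si](C)(C)C(C)(C)C)cc1)c1ccc(O[Si](C)(C)C(C)(C)C)cc1 | intermediate
10 | O-silylated para-quinone methide cation from 9 by loss of water at C4 (not isolated) | O=C([C@@H](c1cc(O[Si](C)(C)C(C)(C)C)cc(O[Si](C)(C)C(C)(C)C)c1)[C@@H](c1cc(O[Si](C)(C)C(C)(C)C)cc(O[Si](C)(C)C(C)(C)C)c1)C=C1C=CC(=[O+][Si](C)(C)C(C)(C)C)C=C1)c1ccc(O[Si](C)(C)C(C)(C)C)cc1 | intermediate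
11 | [(1R,2S,3R)-2-[3,5-bis(TBSO)phenyl]-5,7-bis(TBSO)-1-[4-(TBSO)phenyl]-2,3-dihydro-1H-inden-3-yl][4-(TBSO)phenyl]methanone | CC(C)(C)[Si](C)(C)Oc1ccc([C@@H]2c3c(O[Si](C)(C)C(C)(C)C)cc(O[Si](C)(C)C(C)(C)C)cc3[C@H](C(=O)c3ccc(O[Si](C)(C)C(C)(C)C)cc3)[C@H]2c2cc(O[Si](C)(C)C(C)(C)C)cc(O[Si](C)(C)C(C)(C)C)c2)cc1 | intermediate
12 | (S)-[(1R,2S,3R)-2-[3,5-bis(TBSO)phenyl]-5,7-bis(TBSO)-1-[4-(TBSO)phenyl]-2,3-dihydro-1H-inden-3-yl][4-(TBSO)phenyl]methanol | CC(C)(C)[Si](C)(C)Oc1ccc([C@@H]2c3c(O[Si](C)(C)C(C)(C)C)cc(O[Si](C)(C)C(C)(C)C)cc3[C@H]([C@H](O)c3ccc(O[Si](C)(C)C(C)(C)C)cc3)[C@H]2c2cc(O[Si](C)(C)C(C)(C)C)cc(O[Si](C)(C)C(C)(C)C)c2)cc1 | intermediate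
13 | (1R,2S,3R)-2-(3,5-dihydroxyphenyl)-3-[(S)-hydroxy(4-hydroxyphenyl)methyl]-1-(4-hydroxyphenyl)-2,3-dihydro-1H-indene-5,7-diol | Oc1ccc([C@@H]2c3c(O)cc(O)cc3[C@H]([C@H](O)c3ccc(O)cc3)[C@H]2c2cc(O)cc(O)c2)cc1 | target

## Step count and risks

Total step count: 8. Longest linear sequence: 7 steps (1 or 3 to 13).

Steps most likely to fail:

Step 6. In the hydrogenation stage the two carbonyl groups may be discriminated incompletely, or both may be reduced. In the acid stage the cation may lose the C2 proton (eroding configuration at C2), be captured by the ketone oxygen, or be attacked only slowly because silyl ethers donate less than free phenols. The fallback sets out from 8 and comes back at 11. The hydrogenation is run as a separate operation and 9 is isolated and freed from over-reduced material. Bu4NF/AcOH then removes the six silyl groups to give (2R,3S,4S)-2,3-bis(3,5-dihydroxyphenyl)-4-hydroxy-1,4-bis(4-hydroxyphenyl)butan-1-one F1. In warm hexafluoro-2-propanol/water this para-hydroxybenzylic alcohol should lose water to the neutral para-quinone methide, which the free resorcinol ring attacks as in the biosynthesis, giving [(1R,2S,3R)-2-(3,5-dihydroxyphenyl)-5,7-dihydroxy-1-(4-hydroxyphenyl)-2,3-dihydro-1H-inden-3-yl](4-hydroxyphenyl)methanone F2. Silylation of all six phenols (TBSCl, imidazole, DMF) returns to 11.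

Step 7. Facial selectivity may be poor if the indanyl carbon competes with the aryl ring as the large substituent, or if the inherent Felkin–Anh-type bias of C3, which is expected to favour the other epimer, wins over the reagent. The fallback sets out from 11 and comes back at 13. Reduction under substrate control (NaBH4, MeOH/THF, or the matched enantiomer of the oxazaborolidine) should give the (R)-carbinol epimer of 12 F3. Mitsunobu inversion (4-nitrobenzoic acid, PPh3, DIAD, toluene, 0 °C) should give the (S)-4-nitrobenzoate of 12 F4. K2CO3 in MeOH then cleaves the ester and the six aryl silyl ethers in one operation to 13.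

Step 5. Displacement of the hindered secondary bromide by the hindered enolate may be slow or give way to O-alkylation, and the base equilibration may fail to enrich one diastereomer if the meso isomer does not crystallise selectively. The fallback sets out from 7 (any dl/meso ratio) and comes back at 8. TsOH in toluene at reflux cyclodehydrates the 1,4-diketone (Paal–Knorr furan synthesis) to 3,4-bis[3,5-bis(TBSO)phenyl]-2,5-bis[4-(TBSO)phenyl]furan F5. mCPBA (CH2Cl2, 0 °C) opens the furan oxidatively to (Z)-2,3-bis[3,5-bis(TBSO)phenyl]-1,4-bis[4-(TBSO)phenyl]but-2-ene-1,4-dione F6. Syn addition of H2 over Pd/C (EtOAc) to the (Z)-alkene should give the meso diketone 8 stereospecifically.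

Further compounds
F1 | step 6 | (2R,3S,4S)-2,3-bis(3,5-dihydroxyphenyl)-4-hydroxy-1,4-bis(4-hydroxyphenyl)butan-1-one | O=C([C@@H](c1cc(O)cc(O)c1)[C@@H](c1cc(O)cc(O)c1)[C@H](O)c1ccc(O)cc1)c1ccc(O)cc1
F2 | step 6 | [(1R,2S,3R)-2-(3,5-dihydroxyphenyl)-5,7-dihydroxy-1-(4-hydroxyphenyl)-2,3-dihydro-1H-inden-3-yl](4-hydroxyphenyl)methanone | Oc1ccc([C@@H]2c3c(O)cc(O)cc3[C@H](C(=O)c3ccc(O)cc3)[C@H]2c2cc(O)cc(O)c2)cc1
F3 | step 7 | (R)-carbinol epimer of 12 | CC(C)(C)[Si](C)(C)Oc1ccc([C@@H]2c3c(O[Si](C)(C)C(C)(C)C)cc(O[Si](C)(C)C(C)(C)C)cc3[C@H]([C@@H](O)c3ccc(O[Si](C)(C)C(C)(C)C)cc3)[C@H]2c2cc(O[Si](C)(C)C(C)(C)C)cc(O[Si](C)(C)C(C)(C)C)c2)cc1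
F4 | step 7 | (S)-4-nitrobenzoate of 12 | CC(C)(C)[Si](C)(C)Oc1ccc([C@@H]2c3c(O[Si](C)(C)C(C)(C)C)cc(O[Si](C)(C)C(C)(C)C)cc3[C@H]([C@H](OC(=O)c3ccc([N+](=O)[O-])cc3)c3ccc(O[Si](C)(C)C(C)(C)C)cc3)[C@H]2c2cc(O[Si](C)(C)C(C)(C)C)cc(O[Si](C)(C)C(C)(C)C)c2)cc1
F5 | step 5 | 3,4-bis[3,5-bis(TBSO)phenyl]-2,5-bis[4-(TBSO)phenyl]furan | CC(C)(C)[Si](C)(C)Oc1ccc(cc1)-c1oc(-c2ccc(O[Si](C)(C)C(C)(C)C)cc2)c(-c2cc(O[Si](C)(C)C(C)(C)C)cc(O[Si](C)(C)C(C)(C)C)c2)c1-c1cc(O[Si](C)(C)C(C)(C)C)cc(O[Si](C)(C)C(C)(C)C)c1
F6 | step 5 | (Z)-2,3-bis[3,5-bis(TBSO)phenyl]-1,4-bis[4-(TBSO)phenyl]but-2-ene-1,4-dione | O=C(c1ccc(O[Si](C)(C)C(C)(C)C)cc1)/C(c1cc(O[Si](C)(C)C(C)(C)C)cc(O[Si](C)(C)C(C)(C)C)c1)=C(/c1cc(O[Si](C)(C)C(C)(C)C)cc(O[Si](C)(C)C(C)(C)C)c1)C(=O)c1ccc(O[Si](C)(C)C(C)(C)C)cc1
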